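The earlier runs and the new flask are calculated on assumed constants.

Count 3 J for each E: the candidate steps carry E to X, X to L and L to Z with one J apiece, so the whole road to Z costs that much. With n the equivalents of J, the ratio of n to 3 then names the limiting reagent, J below a ratio of 1 and E above it.

common to all: E 0.30 M

|  | J | remark | time |
|---|---|---|---|
| grey | 0.61 equiv | run made earlier |  |
| amber | 3.3 equiv | run made earlier |  |
| larch | 0.950 equiv |  | 10 min |
| elm | 1.90 equiv |  | 10 min |
| oak | 3.80 equiv |  | 10 min |

| run | time / min | E / % | X / % |
|---|---|---|---|
| grey | 0.500 | 63.3 | 21.7 |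
| grey | 1.50 | 47.5 | 26.1 |
| grey | 3.00 | 43.0 | 27.4 |
| grey | 4.00 | 42.7 | 27.8 |
| grey | 6.00 | 41.5 | 28.2 |
| grey | 8.00 | 41.5 | 27.8 |
| grey | 10.0 | 39.8 | 26.8 |
| amber | 0.500 | 15.0 | 19.1 |
| amber | 1.50 | 3.7 | 6.7 |
| amber | 3.00 | 1.5 | 2.3 |
| amber | 4.00 | 2.2 | 1.9 |
| amber | 6.00 | 0.1 | 1.1 |
| amber | 8.00 | 0.3 | 0 |
| amber | 10.0 | 0 | 0 |

(readings scatter by 0.5 percentage points)

- D is meant together with its G
- the earlier runs were read with a standard deviation of 0.5 percentage points
- candidate steps: E + J -> X + D; J + X -> L + D; J + L -> Z + D; E + D <-> G; E + D -> Q
- what has gone from E into another species counts as reacted, even if it can come back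

1. part of the E that has reacted at the end, larch
2. part of the E that has reacted at the end, elm
3. part of the E that has reacted at the end, oak
4. what raising the equivalents of J from its lowest to its highest value here does to the part of the E that has reacted (changes below 5 percentage points count as none) (it falls / no change / it rises)

The ratio is 0.317 for larch, 0.633 for elm and 1.27 for oak, so the crossing lies between elm and oak. Amber, at 1.10, stands just above it, and its E and X read 0% and 0% at 10.0 min. Grey, at 0.203, stands below it and still reads 39.8% of E at that time.

Grey also shows where the rule of thumb stops working. Its reacted part, 60.2%, is 2.96 times its ratio, while X still reads 26.8%, so below the crossing I trust the count for which charge goes first and not for how much E has reacted.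

Above the crossing the count gives a number. For oak I expect 21.1% of the charged J to stay free, and this share, the charged J left once each E has taken 3, is the surplus s that I carry. So I commit to E going first in oak, to J going first in larch and elm, and to a reacted part that climbs with n.

The forecast gives 77%, 96% and 100% for the reacted part, says that with more J it rises, and says of oak: “J stays in excess, as in amber”.

The flasks give 75.6% for larch, 93.1% for elm and >99.9% for oak as the reacted part, and from larch to oak it rises, by 24 percentage points. Oak's answer moves by 5 points once J is lowered to 2.12 equiv, a charge lower than the crossing, so the border for conversion lies apart from the border for the limiting reagent. The surplus s of 21.1% stands against 22.2% of J free at the end of oak.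

    E + J → X + D (k = 0.0860 M⁻¹ s⁻¹)
    J + X → L + D (k = 0.110 M⁻¹ s⁻¹)
    J + L → Z + D (k = 0.0900 M⁻¹ s⁻¹)
    E + D ⇌ G, settled at all times (K = 2.00 M⁻¹)
    E + D → Q (k = 0.00220 M⁻¹ s⁻¹)

In a neighbour flask, elm's recipe with 7.60 equiv of J, s comes to 60.5%. The computed flask ends with 61% of its J free and 99.6% of its E as Z.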